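**Strategy**

Ring A of the flavone carries oxygen at C5, C7 and C8, a lone hydrogen at C6, the C4 carbonyl on C4a and O1 on C8a. This pentasubstituted benzene is disconnected into a C5–C8 tetraoxygenated silyl ketene acetal diene and a two-carbon bromoalkynoate that supplies C4a and C8a. One Diels–Alder/aromatisation forms C4a–C5 and C8–C8a, closes ring A and places every substituent, leaving an ester (future C4) beside a bromide (future O1 site). The precursors are (1E,3Z)-1,3,4-trimethoxy-1-(trimethylsilyloxy)buta-1,3-diene and methyl 3-bromopropiolate. Enolate acylation and CuI-catalysed O-arylation then close ring C.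

Key step: step 4

Remark on the chemistry: the C1 geometry of diene 5 is drawn as 1E but is immaterial, because C1 becomes aromatic C5; salts that exist only until work-up (phenoxide in step 5, carboxylate in step 6, diketonate in steps 7 and 8) are treated as forms of the numbered compounds.

**Route**

Step 1
Reactants: 1 methyl 4-methoxyacetoacetate
Product: 3 methyl (E)-3,4-dimethoxybut-2-enoate, via dimethyl ketal 2 (not isolated)
Conditions: HC(OMe)3 (neat), cat. H2SO4, rt; then distil
Reagents that add atoms: trimethyl orthoformate, COC(OC)OC
Why: Acid-catalysed ketalisation of the ketone by the orthoformate followed by loss of methanol towards the ester (enol ether formation from a beta-keto ester) should give the conjugated push–pull enol ether, the E isomer being the thermodynamic one, while the C4 methyl ether is a spectator.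

Step 2
Reactants: 3 methyl (E)-3,4-dimethoxybut-2-enoate
Product: 5 (1E,3Z)-1,3,4-trimethoxy-1-(trimethylsilyloxy)buta-1,3-diene, via lithium dienolate 4 (not isolated)
Conditions: LiN(i-Pr)2, THF, −78 °C; then Me3SiCl, −78 °C to rt; pentane, filter, concentrate, use at once
Reagents that add atoms: chlorotrimethylsilane, C[Si](C)(C)Cl
Why: Kinetic gamma-deprotonation of the vinylogous ester (the gamma CH2 lies cis to the ester) and O-silylation of the dienolate is the standard vinylogous silyl ketene acetal synthesis, and the C4 methoxy group should settle cis to the C3 methoxy group, pointing away from C2, to avoid 1,3-strain in the U-shaped dienolate.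

Step 3
Reactants: 6 methyl propiolate
Product: 7 methyl 3-bromopropiolate
Conditions: NBS, cat. AgNO3, acetone, rt
Reagents that add atoms: N-bromosuccinimide, O=C1CCC(=O)N1Br
Why: Silver-catalysed electrophilic bromination of the terminal alkyne C–H by NBS is the standard preparation of 3-bromopropiolates and leaves the ester untouched.

Step 4
Reactants: 5 (1E,3Z)-1,3,4-trimethoxy-1-(trimethylsilyloxy)buta-1,3-diene; 7 methyl 3-bromopropiolate
Product: 10 methyl 2-bromo-6-hydroxy-3,4-dimethoxybenzoate, via cyclohexadiene cycloadduct 8 (not isolated), via aryl silyl ether 9 (not isolated)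
Conditions: 5 (1.3 equiv), toluene, −20 °C to rt; then 1 M HCl, THF, rt
Reagents that add atoms: none
Why: The electron-rich diene and the electron-poor bromoalkynoate should combine in a normal-electron-demand, strongly asynchronous (4+2) cycloaddition in which the nucleophilic C4 terminus of the diene (flavone C8) attacks the beta carbon of the ynoate (C8a, bearing Br) and the ketene acetal carbon (C5) closes onto the alpha carbon (C4a). The closest known reaction type is the Diels–Alder benzannulation of 1-alkoxy-1-silyloxy dienes with alkynoates and 3-halopropiolates to give salicylates. Ring A is closed as a six-membered carbocycle by this intermolecular cycloaddition, which forms C4a–C5 and C8–C8a; adduct 8 then loses methanol from the C5 ketal and the C8 hydrogen (1,4-elimination driven by aromatisation) to give silyl ether 9, which dilute acid cleaves to the phenol. No stereocentre survives, so the sp3 centres of 8 need no control. The step needs regioselectivity, which the three donor oxygens on C1 and C3 of the diene (against one on C4) and the beta-electrophilic ynoate secure, and it needs the reactive s-cis conformer, which the outward (3Z) methoxy group allows. Any material that aromatises by loss of silanol instead is the methyl ether 11 and converges in the next step.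

Step 5
Reactants: 10 methyl 2-bromo-6-hydroxy-3,4-dimethoxybenzoate
Product: 11 methyl 2-bromo-3,4,6-trimethoxybenzoate
Conditions: MeI, K2CO3, DMF, 40 °C
Reagents that add atoms: iodomethane, CI
Why: Williamson ether synthesis, in which the salicylate OH is the only acidic site and the ester and the aryl bromide are inert to carbonate and iodomethane.

Step 6
Reactants: 11 methyl 2-bromo-3,4,6-trimethoxybenzoate
Product: 12 2-bromo-3,4,6-trimethoxybenzoic acid
Conditions: KOH, DMSO–H2O, 80 °C; then cold 1 M HCl to pH 2
Reagents that add atoms: potassium hydroxide, [K+].[OH-]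
Why: Saponification of the methyl ester, run hot in aqueous DMSO because the carbonyl is flanked by two ortho substituents; the aryl ethers and the unactivated aryl bromide should survive hydroxide, and cold, brief acidification should avoid protodecarboxylation of the electron-rich acid.

Step 7
Reactants: 12 2-bromo-3,4,6-trimethoxybenzoic acid; 13 2',3',4'-trimethoxyacetophenone
Product: 16 1-(2-bromo-3,4,6-trimethoxyphenyl)-3-(2,3,4-trimethoxyphenyl)propane-1,3-dione, via acid chloride 14 (not isolated), via lithium enolate 15 (not isolated)
Conditions: 12, (COCl)2, cat. DMF, CH2Cl2, 0 °C to rt, evaporate; then add in THF to 13 (2.1 equiv), LiN(SiMe3)2 (2.1 equiv), THF, −78 to 0 °C; aq. NH4Cl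
Reagents that add atoms: none
Why: Claisen-type C-acylation of a preformed ketone lithium enolate by an acid chloride (made with oxalyl chloride through the chloroiminium catalyst), with two equivalents of enolate so that the second deprotonates the more acidic 1,3-diketone as it forms and stops double acylation.

Step 8
Reactants: 16 1-(2-bromo-3,4,6-trimethoxyphenyl)-3-(2,3,4-trimethoxyphenyl)propane-1,3-dione
Product: 17 2',3',4',5,7,8-hexamethoxyflavone
Conditions: CuI (10 mol %), 1,10-phenanthroline (20 mol %), K2CO3, DMF, 100 °C
Reagents that add atoms: none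
Why: Ullmann-type intramolecular O-arylation, in which the C2 enol oxygen of the diketone, held next to the C8a–Br bond, couples under monovalent copper catalysis to form O1–C8a in a six-membered ring closure, a known cyclisation of 1-(2-bromoaryl)-1,3-diketones to flavones.

**Compound list**

1 | methyl 4-methoxyacetoacetate (methyl 4-methoxy-3-oxobutanoate) | COCC(=O)CC(=O)OC | starting material
2 | methyl 3,3,4-trimethoxybutanoate (dimethyl ketal) | COCC(OC)(OC)CC(=O)OC | intermediate (not isolated)
3 | methyl (E)-3,4-dimethoxybut-2-enoate | CO/C(COC)=C/C(=O)OC | intermediate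
4 | lithium (1Z,3Z)-1,3,4-trimethoxybuta-1,3-dien-1-olate | CO/C=C(OC)/C=C(\OC)[O-].[Li+] | intermediate (not isolated)
5 | (1E,3Z)-1,3,4-trimethoxy-1-(trimethylsilyloxy)buta-1,3-diene | CO/C=C(OC)/C=C(\OC)O[Si](C)(C)C | intermediate
6 | methyl propiolate | C#CC(=O)OC | starting material
7 | methyl 3-bromopropiolate | COC(=O)C#CBr | intermediate
8 | methyl 2-bromo-3,4,6-trimethoxy-6-(trimethylsilyloxy)cyclohexa-1,4-diene-1-carboxylate (racemic, mixture of diastereomers; both sp3 centres are lost on aromatisation) | COC(=O)C1=C(Br)C(OC)C(OC)=CC1(OC)O[Si](C)(C)C | intermediate (not isolated)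
9 | methyl 2-bromo-3,4-dimethoxy-6-(trimethylsilyloxy)benzoate | COC(=O)c1c(O[Si](C)(C)C)cc(OC)c(OC)c1Br | intermediate (not isolated)
10 | methyl 2-bromo-6-hydroxy-3,4-dimethoxybenzoate | COC(=O)c1c(O)cc(OC)c(OC)c1Br | intermediate
11 | methyl 2-bromo-3,4,6-trimethoxybenzoate | COC(=O)c1c(OC)cc(OC)c(OC)c1Br | intermediate
12 | 2-bromo-3,4,6-trimethoxybenzoic acid | OC(=O)c1c(OC)cc(OC)c(OC)c1Br | intermediate
13 | 2',3',4'-trimethoxyacetophenone | CC(=O)c1ccc(OC)c(OC)c1OC | starting material
14 | 2-bromo-3,4,6-trimethoxybenzoyl chloride | O=C(Cl)c1c(OC)cc(OC)c(OC)c1Br | intermediate (not isolated)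
15 | lithium 1-(2,3,4-trimethoxyphenyl)ethen-1-olate | [Li+].[O-]C(=C)c1ccc(OC)c(OC)c1OC | intermediate (not isolated)
16 | 1-(2-bromo-3,4,6-trimethoxyphenyl)-3-(2,3,4-trimethoxyphenyl)propane-1,3-dione | COc1ccc(C(=O)CC(=O)c2c(OC)cc(OC)c(OC)c2Br)c(OC)c1OC | intermediate
17 | 2',3',4',5,7,8-hexamethoxyflavone | COc1ccc(-c2cc(=O)c3c(OC)cc(OC)c(OC)c3o2)c(OC)c1OC | target

**Step count and risks**

Total steps: 8. Longest linear sequence: 7 steps (steps 1, 2, 4, 5, 6, 7, 8); step 3 is the one-step side branch.

Steps most likely to fail:

1. Step 4 (cycloaddition and aromatisation). What may go wrong: bromine transfer from the ynoate to the ketene acetal carbon (halophilic attack), conjugate addition that stops at the open-chain stage, or decomposition of the diene before it reacts. The fallback takes ring A from an arene and closes ring C by Baker–Venkataraman-type acylation and cyclodehydration; it sets out from 13 and returns at 17. Haloform oxidation of 13 (NaOCl, NaOH) should give 2,3,4-trimethoxybenzoic acid F1, and (COCl)2 with cat. DMF its chloride, 2,3,4-trimethoxybenzoyl chloride F2. Friedel–Crafts acetylation of commercial 1,2,3,5-tetramethoxybenzene with AcCl/AlCl3, in which AlCl3 should also cleave the methoxy group squeezed between the new ketone and a neighbouring methoxy group, should give 2'-hydroxy-3',4',6'-trimethoxyacetophenone F3. F3 with excess LiN(SiMe3)2 and F2 in THF should give 1-(2-hydroxy-3,4,6-trimethoxyphenyl)-3-(2,3,4-trimethoxyphenyl)propane-1,3-dione F4, and H2SO4 in AcOH should close it to 17 by cyclodehydration.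

2. Step 2 (diene formation). What may go wrong: the C4 methoxy group ends up pointing inward (3E), the ester enolate condenses with unreacted ester, or the silyl ketene acetal hydrolyses on handling. The fallback uses a 1,3-bis(silyloxy) diene made directly from the keto ester, so that the C7 oxygen arrives as a phenol; it sets out from 1 and returns at 11. Me3SiCl/Et3N should convert 1 into methyl 4-methoxy-3-(trimethylsilyloxy)but-2-enoate F5. LiN(i-Pr)2 then Me3SiCl (THF, −78 °C) should give (3Z)-1,4-dimethoxy-1,3-bis(trimethylsilyloxy)buta-1,3-diene F6. Cycloaddition with 7 should give methyl 2-bromo-3,6-dimethoxy-4,6-bis(trimethylsilyloxy)cyclohexa-1,4-diene-1-carboxylate F7, which dilute HCl should aromatise and desilylate to methyl 2-bromo-4,6-dihydroxy-3-methoxybenzoate F8. Excess MeI with K2CO3 in DMF should methylate both phenols and give 11.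

3. Step 7 (C-acylation). What may go wrong: O-acylation or double acylation of the enolate, or slow attack on the acyl chloride flanked by two ortho substituents. The fallback exchanges the roles of nucleophile and electrophile; it sets out from 12 and returns at 16. Acid chloride 14, made from 12 as before, with MeNH(OMe)·HCl and pyridine should give 2-bromo-N,3,4,6-tetramethoxy-N-methylbenzamide F9. MeMgBr (THF, 0 °C to rt) should give 1-(2-bromo-3,4,6-trimethoxyphenyl)ethan-1-one F10. Claisen condensation of F10 with commercial methyl 2,3,4-trimethoxybenzoate (NaH, THF, reflux) should give 16.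

**Further compounds**

F1 | step 4 | 2,3,4-trimethoxybenzoic acid | COc1ccc(C(=O)O)c(OC)c1OC
F2 | step 4 | 2,3,4-trimethoxybenzoyl chloride | COc1ccc(C(=O)Cl)c(OC)c1OC
F3 | step 4 | 2'-hydroxy-3',4',6'-trimethoxyacetophenone | CC(=O)c1c(O)c(OC)c(OC)cc1OC
F4 | step 4 | 1-(2-hydroxy-3,4,6-trimethoxyphenyl)-3-(2,3,4-trimethoxyphenyl)propane-1,3-dione | COc1ccc(C(=O)CC(=O)c2c(O)c(OC)c(OC)cc2OC)c(OC)c1OC
F5 | step 2 | methyl 4-methoxy-3-(trimethylsilyloxy)but-2-enoate (E/Z mixture, geometry not defined) | COCC(O[Si](C)(C)C)=CC(=O)OC
F6 | step 2 | (3Z)-1,4-dimethoxy-1,3-bis(trimethylsilyloxy)buta-1,3-diene (C1 geometry not defined) | CO/C=C(O[Si](C)(C)C)/C=C(OC)O[Si](C)(C)C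
F7 | step 2 | methyl 2-bromo-3,6-dimethoxy-4,6-bis(trimethylsilyloxy)cyclohexa-1,4-diene-1-carboxylate (racemic, mixture of diastereomers) | COC(=O)C1=C(Br)C(OC)C(O[Si](C)(C)C)=CC1(OC)O[Si](C)(C)C
F8 | step 2 | methyl 2-bromo-4,6-dihydroxy-3-methoxybenzoate | COC(=O)c1c(O)cc(O)c(OC)c1Br
F9 | step 7 | 2-bromo-N,3,4,6-tetramethoxy-N-methylbenzamide | CON(C)C(=O)c1c(OC)cc(OC)c(OC)c1Br
F10 | step 7 | 1-(2-bromo-3,4,6-trimethoxyphenyl)ethan-1-one | CC(=O)c1c(OC)cc(OC)c(OC)c1Br
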